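**Retrosynthetic overview**
1. The target is a 2,3-trans-(2S,3S)-2,3-diaryl-2,3-dihydrobenzofuran (benzofuran numbering O1, C2, C3, C3a, C4–C7, C7a; ring A is the benzo ring). The last operations are BBr3 demethylation and, before it, one acid step that turns C2 from cis to trans and removes a spare 4-methoxybenzyl (PMB) group.
2. The key disconnection is C2–C3. It is made by enantioselective intramolecular 1,5-C–H insertion of a donor/donor rhodium carbene (future C3) into the O–CH2 group of a PMB aryl ether (future C2), starting from an achiral benzophenone hydrazone.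
3. Enabling feature: C3a lies between the two oxygen-bearing carbons C4 and C7a of ring A, a 5-alkylresorcinol unit with a local twofold axis through C3a and C6. With the same PMB group on both oxygens the two O–CH2 groups are homotopic; one PMB becomes C2 plus its 4-oxygenated aryl ring, and the other protects the C4 hydroxyl.
4. The hydrazone comes from the N–H ketimine made from 3,5-dimethoxyphenyllithium and a 2,6-bis(PMB-oxy)benzonitrile. The nitrile comes from 4-bromo-2,6-difluorobenzonitrile by double SNAr and a B-alkyl Suzuki–Miyaura coupling with hydroborated 4-methoxystyrene.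
5. Ring order: all four benzene rings are bought, and the dihydrofuran ring is the only ring formed (step 5).

Key step: step 5

Assumption: the sense of induction cannot be predicted with certainty for this doubly ortho-substituted carbene. The enantiomer of Rh2(PTAD)4 (dirhodium tetrakis[(1-adamantyl)(phthalimido)acetate]) is chosen so that it gives S at C3; both mirror images are commercial.

**Step 1**
Reactants: 1 4-bromo-2,6-difluorobenzonitrile; 2 4-methoxybenzyl alcohol (2.2 equiv)
Product: 4 4-bromo-2,6-bis[(4-methoxybenzyl)oxy]benzonitrile, via sodium 4-methoxybenzyl oxide 3 (not isolated)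
Conditions: 2, NaH, THF, 0 °C; then 1, 0 to 65 °C
Reagents that add atoms: none
Why: Twofold nucleophilic aromatic substitution (SNAr): each fluoride sits ortho to the nitrile and is displaced by the alkoxide far faster than the para bromide, the first alkoxy group is meta to the second C–F carbon and so does not deactivate it, and no stereocenter is formed.

**Step 2**
Reactants: 4 4-bromo-2,6-bis[(4-methoxybenzyl)oxy]benzonitrile; 5 4-methoxystyrene; 6 9-borabicyclo[3.3.1]nonane (9-BBN)
Product: 8 2,6-bis[(4-methoxybenzyl)oxy]-4-[2-(4-methoxyphenyl)ethyl]benzonitrile, via B-alkyl-9-BBN 7 (not isolated)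
Conditions: 5, 6 (0.5 M in THF), 0 °C to rt; then 4, Pd(dppf)Cl2 (5 mol %), aq K3PO4, THF/DMF, 60 °C
Reagents that add atoms: none
Why: Anti-Markovnikov hydroboration of the styrene with 9-BBN followed by a B-alkyl Suzuki–Miyaura coupling at the nitrile-activated C–Br bond should install the saturated two-carbon bridge directly, so that no hydrogenation has to be run in the presence of the PMB ethers.

**Step 3**
Reactants: 8 2,6-bis[(4-methoxybenzyl)oxy]-4-[2-(4-methoxyphenyl)ethyl]benzonitrile; 9 1-bromo-3,5-dimethoxybenzene
Product: 12 1-{2,6-bis[(4-methoxybenzyl)oxy]-4-[2-(4-methoxyphenyl)ethyl]phenyl}-1-(3,5-dimethoxyphenyl)methanimine (N–H ketimine), via 3,5-dimethoxyphenyllithium 10 (not isolated), via lithium ketiminate 11 (not isolated)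
Conditions: 9, n-BuLi, THF, −78 °C; then 8, −78 to 0 °C; dry MeOH quench
Reagents that add atoms: none
Why: Bromine–lithium exchange followed by 1,2-addition of the aryllithium to the linear and therefore accessible C≡N group (ketimine synthesis from a nitrile and an organometallic reagent) stops at ketiminate 11, and an anhydrous methanol quench should free the hindered N–H ketimine, which hydrolyses only slowly.

**Step 4**
Reactants: 12 N–H ketimine
Product: 13 [{2,6-bis[(4-methoxybenzyl)oxy]-4-[2-(4-methoxyphenyl)ethyl]phenyl}(3,5-dimethoxyphenyl)methylidene]hydrazine (hydrazone; C=N geometry not defined)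
Conditions: N2H4·H2O (10 equiv), AcOH (20 mol %), EtOH, 80 °C
Reagents that add atoms: hydrazine, NN
Why: Transimination: the acid-activated N–H ketiminium ion is a much better electrophile than the corresponding doubly ortho-substituted ketone, hydrazine is a small alpha-effect nucleophile and loss of volatile ammonia drives the exchange, while the C=N geometry is irrelevant because both isomers give the same diazo compound.

**Step 5**
Reactants: 13 hydrazone
Product: 16 (2R,3S)-3-(3,5-dimethoxyphenyl)-4-[(4-methoxybenzyl)oxy]-2-(4-methoxyphenyl)-6-[2-(4-methoxyphenyl)ethyl]-2,3-dihydro-1-benzofuran (2,3-cis), via diaryldiazomethane 14 (not isolated), via dirhodium carbene 15 (not isolated)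
Conditions: MnO2 (8 equiv), CH2Cl2, rt, filtration through Celite; then Rh2(PTAD)4 (1 mol %, enantiomer chosen for the 3S configuration), CH2Cl2, 0 °C to rt
Reagents that add atoms: none
Why: MnO2 dehydrogenates hydrazone 13 to diaryldiazomethane 14, which loses N2 at an axial site of the chiral dirhodium tetracarboxylate to give the donor/donor carbene 15; the carbene carbon (future C3) takes up the hydridic hydrogen of an O–CH2 group (future C2) and the rhodium-bound benzhydryl carbon collapses at once on the p-anisyl-stabilised oxocarbenium carbon, which forms the C2–C3 bond and releases the catalyst. The closest known reaction type is the enantioselective intramolecular C–H insertion of donor/donor rhodium carbenes generated from 2-(benzyloxy)benzophenone hydrazones, which delivers cis-2,3-diaryl-2,3-dihydrobenzofurans. One ring is closed, the dihydrofuran O1–C2–C3–C3a–C7a, by 1,5-C–H insertion through a five-membered cyclic transition state. C3 is controlled by the catalyst, whose four PTAD ligands leave one face of the carbene open for hydrogen transfer and C–C bond formation, and C2 is controlled by the mechanism, because the ion-pair-like intermediate closes faster than the O–C2 bond rotates and places both aryl groups on the same face, so the (2R,3S)-cis isomer is expected. The step needs site selectivity among the sp3 C–H bonds, and the substrate secures it: only the two O–CH2 groups reach the carbene through a five-membered transition state, they are the most hydridic C–H bonds present (oxygen plus p-anisyl), and they are homotopic by rotation about the C3–C3a bond of the symmetric ring A, so insertion into either one gives the same compound. The two ortho substituents also shield the diazo carbon against azine formation, and only the configuration at C3 has to be carried on, since C2 is corrected in step 6.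

**Step 6**
Reactants: 16 (2R,3S)-cis-dihydrobenzofuran PMB ether
Product: 18 (2S,3S)-3-(3,5-dimethoxyphenyl)-2-(4-methoxyphenyl)-6-[2-(4-methoxyphenyl)ethyl]-2,3-dihydro-1-benzofuran-4-ol (2,3-trans), via trans PMB ether 17 (not isolated)
Conditions: TFA/CH2Cl2 (1:4), pentamethylbenzene (5 equiv), 0 °C to rt, dilute
Reagents that add atoms: none
Why: Acid-catalysed epimerisation of a 2-aryl-2,3-dihydrobenzofuran combined with acidic PMB ether cleavage: the C2–O1 bond ionises reversibly to a secondary p-anisyl-stabilised cation and recloses to the thermodynamically preferred trans ring (C2 goes from R to S while C3 is not touched and stays S), the same acid ionises the primary PMB–O bond and the cation is removed by Friedel–Crafts alkylation of pentamethylbenzene, and the two phenol oxygens of ring A then being equivalent, reclosure cannot give a regioisomer.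

**Step 7**
Reactants: 18 (2S,3S)-trans phenol tetramethyl ether
Product: 19 5-{(2S,3S)-4-hydroxy-2-(4-hydroxyphenyl)-6-[2-(4-hydroxyphenyl)ethyl]-2,3-dihydro-1-benzofuran-3-yl}benzene-1,3-diol (target)
Conditions: BBr3 (10 equiv), CH2Cl2, −78 to 0 °C; ice-water
Reagents that add atoms: none
Why: Lewis-acid cleavage of the four aryl methyl ethers (BBr3 demethylation) should leave the stereocenters as they are, because the trans ring is already the thermodynamic isomer, so any reversible opening at C2 returns the same (2S,3S) compound, and the saturated two-carbon bridge offers no alkene for cationic side reactions.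

**Compound list**
1 | 4-bromo-2,6-difluorobenzonitrile | N#Cc1c(F)cc(Br)cc1F | starting material
2 | 4-methoxybenzyl alcohol | COc1ccc(CO)cc1 | starting material
3 | sodium 4-methoxybenzyl oxide | [Na+].[O-]Cc1ccc(OC)cc1 | intermediate (not isolated)
4 | 4-bromo-2,6-bis[(4-methoxybenzyl)oxy]benzonitrile | N#Cc1c(OCc2ccc(OC)cc2)cc(Br)cc1OCc1ccc(OC)cc1 | intermediate
5 | 4-methoxystyrene | C=Cc1ccc(OC)cc1 | starting material
6 | 9-borabicyclo[3.3.1]nonane (9-BBN) | B1C2CCCC1CCC2 | starting material
7 | 9-[2-(4-methoxyphenyl)ethyl]-9-borabicyclo[3.3.1]nonane | COc1ccc(CCB2C3CCCC2CCC3)cc1 | intermediate (not isolated)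
8 | 2,6-bis[(4-methoxybenzyl)oxy]-4-[2-(4-methoxyphenyl)ethyl]benzonitrile | COc1ccc(CCc2cc(OCc3ccc(OC)cc3)c(C#N)c(OCc3ccc(OC)cc3)c2)cc1 | intermediate
9 | 1-bromo-3,5-dimethoxybenzene | COc1cc(Br)cc(OC)c1 | starting material
10 | 3,5-dimethoxyphenyllithium | [Li]c1cc(OC)cc(OC)c1 | intermediate (not isolated)
11 | lithium ketiminate (N-lithio derivative of 12) | COc1ccc(CCc2cc(OCc3ccc(OC)cc3)c(C(=N[Li])c3cc(OC)cc(OC)c3)c(OCc3ccc(OC)cc3)c2)cc1 | intermediate (not isolated)
12 | N–H ketimine, 1-{2,6-bis[(4-methoxybenzyl)oxy]-4-[2-(4-methoxyphenyl)ethyl]phenyl}-1-(3,5-dimethoxyphenyl)methanimine | COc1ccc(CCc2cc(OCc3ccc(OC)cc3)c(C(=N)c3cc(OC)cc(OC)c3)c(OCc3ccc(OC)cc3)c2)cc1 | intermediate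
13 | hydrazone of the same diaryl ketone skeleton | COc1ccc(CCc2cc(OCc3ccc(OC)cc3)c(C(=NN)c3cc(OC)cc(OC)c3)c(OCc3ccc(OC)cc3)c2)cc1 | intermediate
14 | 2-[diazo(3,5-dimethoxyphenyl)methyl]-1,3-bis[(4-methoxybenzyl)oxy]-5-[2-(4-methoxyphenyl)ethyl]benzene | COc1ccc(CCc2cc(OCc3ccc(OC)cc3)c(C(=[N+]=[N-])c3cc(OC)cc(OC)c3)c(OCc3ccc(OC)cc3)c2)cc1 | intermediate (not isolated)
15 | dirhodium-bound diarylcarbene (the SMILES shows only the rhodium atom that carries the carbene; the second rhodium and the four PTAD ligands are left out) | COc1ccc(CCc2cc(OCc3ccc(OC)cc3)c(C(=[Rh])c3cc(OC)cc(OC)c3)c(OCc3ccc(OC)cc3)c2)cc1 | intermediate (not isolated)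
16 | (2R,3S)-3-(3,5-dimethoxyphenyl)-4-[(4-methoxybenzyl)oxy]-2-(4-methoxyphenyl)-6-[2-(4-methoxyphenyl)ethyl]-2,3-dihydro-1-benzofuran (cis) | COc1ccc(CCc2cc(OCc3ccc(OC)cc3)c3c(c2)O[C@@H](c2ccc(OC)cc2)[C@H]3c2cc(OC)cc(OC)c2)cc1 | intermediate
17 | (2S,3S)-3-(3,5-dimethoxyphenyl)-4-[(4-methoxybenzyl)oxy]-2-(4-methoxyphenyl)-6-[2-(4-methoxyphenyl)ethyl]-2,3-dihydro-1-benzofuran (trans) | COc1ccc(CCc2cc(OCc3ccc(OC)cc3)c3c(c2)O[C@H](c2ccc(OC)cc2)[C@H]3c2cc(OC)cc(OC)c2)cc1 | intermediate (not isolated)
18 | (2S,3S)-3-(3,5-dimethoxyphenyl)-2-(4-methoxyphenyl)-6-[2-(4-methoxyphenyl)ethyl]-2,3-dihydro-1-benzofuran-4-ol (trans) | COc1ccc(CCc2cc(O)c3c(c2)O[C@H](c2ccc(OC)cc2)[C@H]3c2cc(OC)cc(OC)c2)cc1 | intermediate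
19 | 5-{(2S,3S)-4-hydroxy-2-(4-hydroxyphenyl)-6-[2-(4-hydroxyphenyl)ethyl]-2,3-dihydro-1-benzofuran-3-yl}benzene-1,3-diol | Oc1ccc(CCc2cc(O)c3c(c2)O[C@H](c2ccc(O)cc2)[C@H]3c2cc(O)cc(O)c2)cc1 | target

**Step count**
Total step count: 7. Longest linear sequence: 7 (1 → 4 → 8 → 12 → 13 → 16 → 18 → 19).

**Steps most likely to fail**

Step 5.
- What may go wrong: weak enantiofacial discrimination. The ring A aryl group with its two ortho substituents is forced out of the carbene plane and fills the chiral pocket differently from simpler substrates. Slow nitrogen loss at the shielded diazo carbon would also let an uncatalysed thermal insertion compete.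
- Fallback: stereocontrol is moved from the catalyst to a classical resolution through the free C4 hydroxyl. It sets out from 18 of insufficient enantiomeric purity.
- Acylation with (1S)-(−)-camphanic chloride (Et3N, DMAP, CH2Cl2) should give the (2S,3S)-camphanate ester F1 beside the (2R,3R)-camphanate ester F2.
- The two diastereomers are separated by crystallisation or chromatography. LiOH in THF/H2O then cleaves F1, and the fallback comes back to the route at 18.

Step 4.
- What may go wrong: slow attack of hydrazine at the C=N carbon flanked by two ortho alkoxy groups, with competing hydrolysis by the water of hydrazine hydrate to the unreactive ketone.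
- Fallback: the N–N bond is built on the exposed nitrogen instead of the shielded carbon, the classical entry to sterically congested diaryldiazomethanes. It sets out from 12.
- NOCl, NaOAc, CH2Cl2, −40 °C should give the N-nitrosoketimine F3, which is kept cold.
- LiAlH4 in Et2O at −78 to 0 °C should reduce it to the diazo compound, and the fallback comes back to the route at 14. The solution of 14 goes directly to the rhodium catalyst, so hydrazone 13 and MnO2 are bypassed.

Step 6.
- What may go wrong: proton loss from C3 of the ring-opened cation, which would erode the configuration at C3, and C-benzylation of the electron-rich ring A by the PMB cation.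
- Fallback: the PMB group is taken off without any cation, and the epimerisation is deferred to a low-temperature boron Lewis acid. It sets out from 16.
- H2 (1 atm), Pd/C, EtOAc should cleave the primary PMB aryl ether faster than the hindered secondary C2–O1 bond and give the (2R,3S)-cis phenol F4.
- BBr3 in CH2Cl2 at −78 to 0 °C should then demethylate and turn C2 to the trans configuration in the same operation. The fallback comes back to the route at 19.

**Further compounds**
F1 | step 5 | (1S,4R)-camphanate ester of (2S,3S)-18 at the C4 oxygen | COc1ccc(CCc2cc(OC(=O)[C@@]34CC[C@@](C)(C(=O)O3)C4(C)C)c3c(c2)O[C@H](c2ccc(OC)cc2)[C@H]3c2cc(OC)cc(OC)c2)cc1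
F2 | step 5 | (1S,4R)-camphanate ester of the (2R,3R) enantiomer of 18 | COc1ccc(CCc2cc(OC(=O)[C@@]34CC[C@@](C)(C(=O)O3)C4(C)C)c3c(c2)O[C@@H](c2ccc(OC)cc2)[C@@H]3c2cc(OC)cc(OC)c2)cc1
F3 | step 4 | N-nitrosoketimine derived from 12 | COc1ccc(CCc2cc(OCc3ccc(OC)cc3)c(C(=NN=O)c3cc(OC)cc(OC)c3)c(OCc3ccc(OC)cc3)c2)cc1
F4 | step 6 | (2R,3S)-3-(3,5-dimethoxyphenyl)-2-(4-methoxyphenyl)-6-[2-(4-methoxyphenyl)ethyl]-2,3-dihydro-1-benzofuran-4-ol (cis) | COc1ccc(CCc2cc(O)c3c(c2)O[C@@H](c2ccc(OC)cc2)[C@H]3c2cc(OC)cc(OC)c2)cc1
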